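The furanone is disconnected at O1–C2, C2–C3 and C3–C4: C2 and C3 become two molecules of carbon monoxide and C4–C5–O1 a trans-epoxide. The key step exploits the pair of adjacent oxidised carbons C2 (lactone carbonyl) and C3 (enol carbon) that sit on benzylic C4 of the furanone ring next to the C5–O1 bond. In one operation cobaltate opens the oxirane at C4, two carbon monoxide units insert and the C5 alkoxide closes the lactone, C5 keeping its configuration. The precursor is the (2R,3R)-oxirane carrying ring A (4-acetoxyphenyl) on C4 and the ring B 4-acetoxy-3-prenylbenzyl group on C5, assembled by a chiral sulfonium ylide epoxidation.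

Key step: step 8

Remark (numbering): furanone atoms are O1, C2 (C=O), C3 (C–OH), C4 (bears ring A), C5 (stereocentre, bears the ring B benzyl group); the target is (5R).

Remark (protecting groups): the phenols are carried as acetates, not silyl ethers, because a 4-silyloxyphenyl oxirane would ionise at C4 under Lewis acid and rearrange to the benzyl ketone, whereas 4-acetoxyphenyl keeps C4 open to SN2 attack and makes the C4–H of the acyl intermediate more acidic.

Assumption: the (1R,4R,5R) enantiomer of isothiocineole is taken to be the one whose benzylic ylides give (2R,3R)-epoxides; this rests on a steric model and not on a recalled result, and if the sense is the reverse the mirror-image sulfide is used with no other change.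

Step 1
Reactants: 1 tyrosol [2-(4-hydroxyphenyl)ethanol]; 2 3-chloro-3-methylbut-1-yne
Product: 3 2-{4-[(2-methylbut-3-yn-2-yl)oxy]phenyl}ethan-1-ol
Conditions: K2CO3, KI, CuI (cat.), acetone, 56 °C
Reagents that add atoms: none
Why: Copper-catalysed O-propargylation of a phenol (Williamson type), in which carbonate ionises only the phenol, so the tertiary propargylic electrophile should be taken up by the phenoxide and not by the neutral primary alcohol.

Step 2
Reactants: 3 2-{4-[(2-methylbut-3-yn-2-yl)oxy]phenyl}ethan-1-ol
Product: 4 2-{4-[(2-methylbut-3-en-2-yl)oxy]phenyl}ethan-1-ol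
Conditions: H2 (1 atm), Pd/CaCO3 poisoned with Pb(OAc)2 (Lindlar catalyst), quinoline, EtOAc, rt
Reagents that add atoms: none
Why: Lindlar semihydrogenation should stop at the terminal alkene because the poisoned palladium surface reduces the alkyne much faster than the hindered vinyl group and leaves the aryl ether intact.

Step 3
Reactants: 4 2-{4-[(2-methylbut-3-en-2-yl)oxy]phenyl}ethan-1-ol
Product: 6 4-(2-hydroxyethyl)-2-(3-methylbut-2-en-1-yl)phenol, via ortho-dienone 5 (not isolated)
Conditions: o-xylene, 135 °C
Reagents that add atoms: none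
Why: Aromatic Claisen rearrangement, in which the [3,3] shift of the 1,1-dimethylallyl ether (accelerated by the gem-dimethyl group) can only deliver the allyl terminus to an ortho carbon because para is blocked, after which dienone 5 rearomatises to the ortho-prenylphenol.

Step 4
Reactants: 6 4-(2-hydroxyethyl)-2-(3-methylbut-2-en-1-yl)phenol
Product: 7 4-(2-hydroxyethyl)-2-(3-methylbut-2-en-1-yl)phenyl acetate
Conditions: Ac2O (1.05 equiv), NaOH (1.05 equiv), H2O/THF, 0 °C
Reagents that add atoms: acetic anhydride, CC(=O)OC(C)=O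
Why: Under Schotten–Baumann conditions only the phenol is present as its anion, so acylation should be chemoselective for the phenolic oxygen and leave the primary alcohol free.

Step 5
Reactants: 7 4-(2-hydroxyethyl)-2-(3-methylbut-2-en-1-yl)phenyl acetate
Product: 8 4-(2-oxoethyl)-2-(3-methylbut-2-en-1-yl)phenyl acetate
Conditions: Dess–Martin periodinane (1.2 equiv), CH2Cl2, 0 °C to rt
Reagents that add atoms: none
Why: Dess–Martin oxidation should take the primary alcohol to the aldehyde under non-basic conditions that spare the aryl acetate and the prenyl alkene and do not enolise the sensitive arylacetaldehyde, which is used at once.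

Step 6
Reactants: 9 4-(bromomethyl)phenyl acetate; 10 (1R,4R,5R)-isothiocineole
Product: 11 (1R,4R,5R)-6-[(4-acetoxyphenyl)methyl]-4,7,7-trimethyl-6-thiabicyclo[3.2.1]octan-6-ium triflate (benzyl on the sulfur face syn to the one-carbon bridge)
Conditions: LiOTf (LiO3SCF3), CH2Cl2/H2O, rt
Reagents that add atoms: lithium trifluoromethanesulfonate, [Li+].[O-]S(=O)(=O)C(F)(F)F
Why: SN2 S-alkylation of the sulfide by the benzylic bromide on the less hindered sulfur lone pair, made irreversible by exchange of bromide for non-nucleophilic triflate in the two-phase medium, should give a single sulfonium diastereomer.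

Step 7
Reactants: 11 (1R,4R,5R)-6-[(4-acetoxyphenyl)methyl]-4,7,7-trimethyl-6-thiabicyclo[3.2.1]octan-6-ium triflate; 8 4-(2-oxoethyl)-2-(3-methylbut-2-en-1-yl)phenyl acetate
Product: 13 4-[(2R,3R)-3-{[4-acetoxy-3-(3-methylbut-2-en-1-yl)phenyl]methyl}oxiran-2-yl]phenyl acetate, via sulfonium ylide 12 (not isolated)
Conditions: P2-Et phosphazene base (1.0 equiv), CH2Cl2, −78 °C; then 8 added slowly, −78 to −40 °C
Reagents that add atoms: none
Why: Asymmetric sulfonium ylide epoxidation (Corey–Chaykovsky type under chiral-sulfide control), in which the preformed ylide 12, conformationally fixed and shielded on one face by the gem-dimethyl group, should add to the aldehyde faster than it deprotonates it and the anti betaine should close with loss of the sulfide, so that the sulfide sets C4 as (R), the anti (trans) pathway sets C5 as (R), and the minor cis isomer of opposite C5 configuration is removed by chromatography.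

Step 8
Reactants: 13 4-[(2R,3R)-3-{[4-acetoxy-3-(3-methylbut-2-en-1-yl)phenyl]methyl}oxiran-2-yl]phenyl acetate; 14 carbon monoxide (two molecules incorporated)
Product: 16 (5R)-4-(4-acetoxyphenyl)-5-{[4-acetoxy-3-(3-methylbut-2-en-1-yl)phenyl]methyl}-3-hydroxyfuran-2(5H)-one, via α-keto lactone 15 (not isolated)
Conditions: [(salph)Al(THF)2][Co(CO)4] (10 mol %; salph = N,N′-bis(3,5-di-tert-butylsalicylidene)-1,2-phenylenediamine dianion), i-Pr2NEt (1.2 equiv), CO (60 bar), toluene, 50 °C; then aq. citric acid
Reagents that add atoms: none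
Why: Proposed new method: the cationic aluminium centre activates the oxirane and [Co(CO)4]− opens it by SN2 attack at benzylic C4 (the C5–O bond is never broken), CO insertion gives the C4 acyl cobalt (C4–C3), the amine removes its doubly activated C4–H so that a second CO inserts (C3–C2), and the aluminium-bound C5 alkoxide then acylates at C2 with release of cobaltate, after which α-keto lactone 15 tautomerises to enol 16. The closest known reaction types are the Lewis acid/cobaltate ring-expanding carbonylation of epoxides to β-lactones and the Co2(CO)8-mediated double carbonylation of benzylic halides to arylpyruvic acids, which likewise passes through an enolised arylacetyl cobalt. The single ring closure is a 5-exo-trig acylation of O1 on C2. No stereocentre is created: C5 keeps the (R) configuration of the oxirane because its bond to oxygen persists, and C4 ends sp2, so inversion there is without consequence. The step needs opening at C4 and not C5, and a second insertion faster than 4-exo closure of the mono-acyl to the β-lactone, β-alkoxide loss or hydride shift to the ketone; the aryl group directs SN2 opening to C4, its para-acetoxy substituent suppresses ionisation and acidifies C4–H, the non-coordinating solvent keeps the alkoxide on aluminium until the α-ketoacyl exists, and high CO pressure suppresses β-hydride elimination.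

Step 9
Reactants: 16 (5R)-4-(4-acetoxyphenyl)-5-{[4-acetoxy-3-(3-methylbut-2-en-1-yl)phenyl]methyl}-3-hydroxyfuran-2(5H)-one
Product: 17 (5R)-3-hydroxy-4-(4-hydroxyphenyl)-5-{[4-hydroxy-3-(3-methylbut-2-en-1-yl)phenyl]methyl}furan-2(5H)-one
Conditions: NH4OAc (excess), MeOH/H2O (4:1), rt; then pH 4 buffer
Reagents that add atoms: none
Why: Ammonium acetate-mediated methanolysis should cleave the two activated aryl acetates at near-neutral pH, conditions under which the alkyl lactone, the enol and the C5–H (not acidic enough to exchange) are left alone.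

Compound list
1 | tyrosol, 2-(4-hydroxyphenyl)ethanol | OCCc1ccc(O)cc1 | starting material
2 | 3-chloro-3-methylbut-1-yne | CC(C)(Cl)C#C | starting material
3 | 2-{4-[(2-methylbut-3-yn-2-yl)oxy]phenyl}ethan-1-ol | C#CC(C)(C)Oc1ccc(CCO)cc1 | intermediate
4 | 2-{4-[(2-methylbut-3-en-2-yl)oxy]phenyl}ethan-1-ol | C=CC(C)(C)Oc1ccc(CCO)cc1 | intermediate
5 | 4-(2-hydroxyethyl)-6-(3-methylbut-2-en-1-yl)cyclohexa-2,4-dien-1-one (ortho-dienone, C6 undefined) | O=C1C=CC(CCO)=CC1CC=C(C)C | intermediate (not isolated)
6 | 4-(2-hydroxyethyl)-2-(3-methylbut-2-en-1-yl)phenol | CC(C)=CCc1cc(CCO)ccc1O | intermediate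
7 | 4-(2-hydroxyethyl)-2-(3-methylbut-2-en-1-yl)phenyl acetate | CC(C)=CCc1cc(CCO)ccc1OC(C)=O | intermediate
8 | 4-(2-oxoethyl)-2-(3-methylbut-2-en-1-yl)phenyl acetate | CC(C)=CCc1cc(CC=O)ccc1OC(C)=O | intermediate
9 | 4-(bromomethyl)phenyl acetate | CC(=O)Oc1ccc(CBr)cc1 | starting material
10 | (1R,4R,5R)-isothiocineole, (1R,4R,5R)-4,7,7-trimethyl-6-thiabicyclo[3.2.1]octane | C[C@@H]1CC[C@@H]2C[C@H]1SC2(C)C | starting material
11 | (1R,4R,5R)-6-[(4-acetoxyphenyl)methyl]-4,7,7-trimethyl-6-thiabicyclo[3.2.1]octan-6-ium triflate, benzyl syn to C8 | C[C@@H]1CC[C@@H]2C[C@H]1[S@@+](Cc1ccc(OC(C)=O)cc1)C2(C)C.[O-]S(=O)(=O)C(F)(F)F | intermediate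
12 | sulfonium ylide of 11 (carbanion on the benzylic carbon) | C[C@@H]1CC[C@@H]2C[C@H]1[S@@+]([CH-]c1ccc(OC(C)=O)cc1)C2(C)C | intermediate (not isolated)
13 | 4-[(2R,3R)-3-{[4-acetoxy-3-(3-methylbut-2-en-1-yl)phenyl]methyl}oxiran-2-yl]phenyl acetate (trans) | CC(C)=CCc1cc(C[C@H]2O[C@@H]2c2ccc(OC(C)=O)cc2)ccc1OC(C)=O | intermediate
14 | carbon monoxide | [C-]#[O+] | starting material
15 | (5R)-4-(4-acetoxyphenyl)-5-{[4-acetoxy-3-(3-methylbut-2-en-1-yl)phenyl]methyl}dihydrofuran-2,3-dione (C4 undefined) | CC(C)=CCc1cc(C[C@H]2OC(=O)C(=O)C2c2ccc(OC(C)=O)cc2)ccc1OC(C)=O | intermediate (not isolated)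
16 | (5R)-4-(4-acetoxyphenyl)-5-{[4-acetoxy-3-(3-methylbut-2-en-1-yl)phenyl]methyl}-3-hydroxyfuran-2(5H)-one | CC(C)=CCc1cc(C[C@H]2OC(=O)C(O)=C2c2ccc(OC(C)=O)cc2)ccc1OC(C)=O | intermediate
17 | (5R)-3-hydroxy-4-(4-hydroxyphenyl)-5-{[4-hydroxy-3-(3-methylbut-2-en-1-yl)phenyl]methyl}furan-2(5H)-one | CC(C)=CCc1cc(C[C@H]2OC(=O)C(O)=C2c2ccc(O)cc2)ccc1O | target

Total step count: 9. Longest linear sequence: 8 steps (steps 1, 2, 3, 4, 5, 7, 8, 9); step 6 is a one-step side branch.

Steps most likely to fail

1. Step 8 (proposed new method). The cobaltate may open the oxirane at C5 instead of C4, the mono-acyl may close to the β-lactone before the second insertion, the enolised acyl may lose the C5 alkoxide, or the Lewis acid may isomerise the oxirane to the ketone. The fallback uses known chemistry only, sets out from 13 and comes back at 16. TiCl4-promoted opening of the oxirane at benzylic C4 by the silyl ketene acetal 1-methoxy-1,2-bis(trimethylsilyloxy)ethene (made from methyl (trimethylsilyloxy)acetate; CH2Cl2, −78 °C, aqueous acid work-up) should give methyl (4R)-3-(4-acetoxyphenyl)-5-[4-acetoxy-3-(3-methylbut-2-en-1-yl)phenyl]-2,4-dihydroxypentanoate F1 with the C5–O bond untouched. Acid-catalysed lactonisation (TsOH cat., toluene, rt) should give the 3-hydroxy γ-lactone F2, a mixture at C3 and C4 but (5R). Dess–Martin oxidation of the C3 carbinol should then lead through 15 to enol 16.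

2. Step 7. Proton transfer from the acidic arylacetaldehyde to the ylide (enolisation and self-condensation) may compete with addition, and incomplete trans selectivity would carry material of the wrong C5 configuration forward; the sense of induction is also an assumption. The fallback avoids both the ylide and aldehyde 8, sets out from 4 (prenyl still masked as the oxidation-inert 1,1-dimethylallyl ether) and comes back at 13. Mitsunobu thioetherification with 1-phenyl-1H-tetrazole-5-thiol (PPh3, DIAD, THF) gives the tetrazolyl thioether F3, and oxidation ((NH4)6Mo7O24, H2O2, EtOH) gives the sulfone F4. Julia–Kocienski olefination with 4-formylphenyl acetate (KN(SiMe3)2, DME, −60 °C) gives the (E)-1,3-diarylpropene F5. Shi epoxidation with the D-fructose-derived ketone (KHSO5 as 2KHSO5·KHSO4·K2SO4, NaHCO3, MeCN/H2O, 0 °C, near-neutral pH to spare the acetate), to which the hindered terminal vinyl group is inert, should give the (2R,3R)-oxirane F6. Thermal Claisen rearrangement (toluene, 110 °C) unveils the ortho-prenylphenol F7, and acetylation (Ac2O, pyridine) gives 13.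

3. Step 3. At the rearrangement temperature the tertiary allyl ether may fragment with loss of isoprene, and the ortho-prenylphenol may cyclise onto its own alkene. The fallback sets out from 1 and comes back at 6. O-allylation (allyl bromide, K2CO3, acetone) gives the allyl ether F8, and aromatic Claisen rearrangement (N,N-diethylaniline, 190 °C) gives the 2-allylphenol F9. Cross-metathesis with 2-methylbut-2-ene (second-generation Grubbs catalyst RuCl2(=CHPh)(PCy3)(H2IMes), CH2Cl2, 40 °C) then builds the prenyl group and gives 6.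

Further compounds
F1 | step 8 | methyl (4R)-3-(4-acetoxyphenyl)-5-[4-acetoxy-3-(3-methylbut-2-en-1-yl)phenyl]-2,4-dihydroxypentanoate (C2, C3 undefined) | COC(=O)C(O)C(c1ccc(OC(C)=O)cc1)[C@H](O)Cc1ccc(OC(C)=O)c(CC=C(C)C)c1
F2 | step 8 | (5R)-4-(4-acetoxyphenyl)-5-{[4-acetoxy-3-(3-methylbut-2-en-1-yl)phenyl]methyl}-3-hydroxydihydrofuran-2(3H)-one (C3, C4 undefined) | CC(C)=CCc1cc(C[C@H]2OC(=O)C(O)C2c2ccc(OC(C)=O)cc2)ccc1OC(C)=O
F3 | step 7 | 5-({2-[4-(2-methylbut-3-en-2-yloxy)phenyl]ethyl}sulfanyl)-1-phenyl-1H-tetrazole | C=CC(C)(C)Oc1ccc(CCSc2nnnn2-c2ccccc2)cc1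
F4 | step 7 | 5-({2-[4-(2-methylbut-3-en-2-yloxy)phenyl]ethyl}sulfonyl)-1-phenyl-1H-tetrazole | C=CC(C)(C)Oc1ccc(CCS(=O)(=O)c2nnnn2-c2ccccc2)cc1
F5 | step 7 | 4-[(1E)-3-{4-[(2-methylbut-3-en-2-yl)oxy]phenyl}prop-1-en-1-yl]phenyl acetate | C=CC(C)(C)Oc1ccc(C/C=C/c2ccc(OC(C)=O)cc2)cc1
F6 | step 7 | 4-[(2R,3R)-3-({4-[(2-methylbut-3-en-2-yl)oxy]phenyl}methyl)oxiran-2-yl]phenyl acetate | C=CC(C)(C)Oc1ccc(C[C@H]2O[C@@H]2c2ccc(OC(C)=O)cc2)cc1
F7 | step 7 | 4-[(2R,3R)-3-{[4-hydroxy-3-(3-methylbut-2-en-1-yl)phenyl]methyl}oxiran-2-yl]phenyl acetate | CC(C)=CCc1cc(C[C@H]2O[C@@H]2c2ccc(OC(C)=O)cc2)ccc1O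
F8 | step 3 | 2-[4-(prop-2-en-1-yloxy)phenyl]ethan-1-ol | C=CCOc1ccc(CCO)cc1
F9 | step 3 | 4-(2-hydroxyethyl)-2-(prop-2-en-1-yl)phenol | C=CCc1cc(CCO)ccc1O
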